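The order in catalyst cannot be read by comparing runs, since eta, theta and zeta all hold 0.12 mM ; it has to come from the shape of a curve.

| setting | eta | theta | zeta | flask |
|---|---|---|---|---|
| left-handed substrate | 0.35 M | 0.55 M | 0.25 M | 0.25 M |
| right-handed substrate | 0.35 M | 0.55 M | 0.25 M | 0.25 M |
| partner | 0.25 M | 0.25 M | 0.38 M | 0.250 M |
| catalyst | 0.12 mM | 0.12 mM | 0.12 mM | 0.12 mM |
| remark | run made earlier | run made earlier | run made earlier |  |

| run | time / h | left-handed product / % | left-handed substrate / % |
|---|---|---|---|
| eta | 0.250 | 1 | 48 |
| eta | 0.833 | 5 | 46 |
| eta | 1.33 | 8 | 45 |
| eta | 2.00 | 7 | 42 |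
| eta | 3.00 | 9 | 43 |
| eta | 4.00 | 13 | 42 |
| theta | 0.333 | 4 | 48 |
| theta | 0.500 | 4 | 49 |
| theta | 0.833 | 3 | 45 |
| theta | 1.33 | 6 | 46 |
| theta | 2.50 | 7 | 41 |
| theta | 4.00 | 9 | 42 |
| zeta | 0.833 | 4 | 42 |
| zeta | 1.50 | 10 | 38 |
| zeta | 2.50 | 15 | 36 |
| zeta | 3.00 | 14 | 40 |
| zeta | 4.00 | 17 | 35 |

(scatter of a reading: 1.5 percentage points)

- apparent order in partner when 10 % of the left-handed substrate and right-handed substrate together are converted (percent change of the rate of making left-handed product for one percent more partner charged)
- apparent order in catalyst when 10 % of the left-handed substrate and right-handed substrate together are converted (percent change of the rate of making left-handed product for one percent more catalyst charged)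
- factor on the rate of making left-handed product when 10 % of the left-handed substrate and right-handed substrate together are converted if partner is charged twice over

- catalyst is single-handed; left-handed substrate and right-handed substrate are mirror images of each other, charged as a racemate, each of them at the stated concentration
- no earlier run changes the charge of catalyst; that part of a forecast is a guess

On logarithmic axes the later readings of left-handed product have a gradient. Eta and theta from 1.33 h and zeta from 1.50 h, each to 4.00 h, give 0.441, 0.368 and 0.541, a mean of a = 0.450, where a is the percent rise of product for one percent more time.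

Suppose product is partner times catalyst times a function of time growing as t^a. More catalyst then reaches a fixed conversion earlier, where the rate is higher, and the apparent order in catalyst is the reciprocal of a, 2.22. The conversion of 10 % takes a share φ = 0.200 of the partner charged, which leverages partner further, so its order is 2.47.

Used over twice the partner, the same power gives a factor of 5.25. But two scattered zeta readings give a gradient of 1.56 from 0.833 h to 1.50 h, steeper than a, and on this reckoning a doubled charge reaches the moment earlier, so one number may not stretch that far and this factor may stand high.

The forecast, noting “Catalyst was never varied, so first order is a guess”, gives 0.6, 1 and 1.5, each lower than this reckoning .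

The flask gives an order in partner of 2.6, an order in catalyst of 2.2 and a doubling factor of 4.35.

    partner + catalyst + left-handed substrate → catalyst + left-handed product (k = 6000 M⁻² h⁻¹)
    partner → decomposed reagent (k = 0.0425 h⁻¹)
    catalyst ⇌ dormant form (K = 3.10, k = 0.701 h⁻¹)
    partner + catalyst + right-handed substrate → catalyst + right-handed product (k = 1020 M⁻² h⁻¹)

At 2.50 h the flask holds 31.8 % of the catalyst charged as catalyst and 68.2 % as dormant form. Carried onto the flask's own curve, a takes left-handed product from 9.24 % at that time to 12.6 % at 5.00 h, and the flask stands at 12.2 %.

All runs come from a simulation for an exercise.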